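The readings stem from a simulated flask from invented constants, and the scatter is random.

A small charge, 0.19 mol% of free catalyst, turns over starting material at 0.10 M in Monday's flask, and the solid reagent starts wholly undissolved. The question is what that flask holds at 30 min.

| setting | Monday's | Saturday's | flask |
|---|---|---|---|
| starting material | 0.10 M | 0.067 M | 0.10 M |
| solid reagent | 1.2 equiv | 1.2 equiv | 1.20 equiv |
| free catalyst | 0.19 mol% | 0.19 mol% | 0.19 mol% |
| remark | the very flask that is asked about, followed so far | run made earlier |  |
| time |  |  | 30 min |

| run | time / min | product / % | starting material / % |
|---|---|---|---|
| Monday's | 0.667 | 0 | 93 |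
| Monday's | 2.00 | 0 | 83 |
| Monday's | 3.00 | 0 | 81 |
| Monday's | 5.00 | 0 | 74 |
| Monday's | 8.00 | 7 | 64 |
| Monday's | 10.0 | 4 | 60 |
| Monday's | 12.0 | 5 | 52 |
| Saturday's | 1.00 | 2 | 95 |
| Saturday's | 3.00 | 0 | 87 |
| Saturday's | 6.00 | 3 | 74 |
| Saturday's | 10.0 | 4 | 70 |
| Saturday's | 12.0 | 7 | 62 |
| Saturday's | 15.0 | 10 | 56 |
| Saturday's | 20.0 | 14 | 46 |

(readings scatter by 2 percentage points)

- solid, in amounts per volume of the solution: solid reagent
- the numbers in the tables scatter by 2 percentage points (one standard deviation)
- steps under discussion: starting material + free catalyst -> free catalyst + open intermediate; free catalyst + open intermediate <-> catalyst intermediate; partner + catalyst intermediate -> free catalyst + product; solid reagent <-> partner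
- at the start none of the solid reagent is in solution

- amount of product at 30 min, in percent of the starting material charged
- the change that raises the amount of product at 30 min, in percent of the starting material charged most ("none" if none brings more than 2 percentage points) (delta / gamma / alpha / none)
- amount of product at 30 min, in percent of the starting material charged, after gamma

- delta: doubling the amount of free catalyst, all else as stated
- gamma: doubling the solubility of the solid reagent, all else as stated
- alpha: doubling the dissolution coefficient of the solid reagent, all else as stated

In the first instants of Monday's flask the opening step runs: by 3.00 min starting material reads 81% and product 0%, an induction period for product. By 12.0 min starting material reads 52% and product 5%, so 43.0% of the charge is unread. In Monday's flask the catalyst intermediate can hold at most 0.19 mol% of it, and the rest is open intermediate.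

What matters next is the last step, which needs catalyst intermediate and dissolved partner, and both start from nothing. Product should therefore rise faster than in proportion to time. Saturday's run shows this, climbing from 4% at 10.0 min to 14% at 20.0 min. The slope of log product against log time there is 1.81, above unity. This time exponent, n, is a reading and carries the scatter.

Toward the end, the reckoning made here holds n constant from Monday's last product reading and gives 26.2% at 30 min.

The forecast is lower: 17%, within 13% to 27%, on the ground of “supply of dissolved partner as limiting”. It names gamma as the best change, giving 30%, within 22% to 45%.

The flask gives 35.9%, above the forecast's high end. The best change is indeed gamma, which gives 60.4%.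

    starting material + free catalyst → free catalyst + open intermediate (k = 466 /M/min)
    free catalyst + open intermediate ⇌ catalyst intermediate (K = 29.7 /M, k = 4910 /M/min)
    partner + catalyst intermediate → free catalyst + product (k = 568 /M/min)
    solid reagent ⇌ partner, rate k4*(cs4 - [partner]) while solid is left; crystals form when [partner] > cs4 (solubility = 0.0520 M, k = 0.0713 /min)

In this flask, half of the turnover of the opening step is done by 8.21 min, but half of that of the step into catalyst intermediate is done later, by 18.5 min. At 30.0 min in this flask open intermediate stands at 39.1%, above the product's 35.9%. Run back from 35.9%, n gives 6.84% at 12.0 min, a gap of 1.9 percentage points from the reading, against a scatter of 2 points. Run forward to 50 min in the same flask, n gives 90.5%, but that flask stands at 65.5%, an exponent of 1.18.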